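**Assumption:** the target SMILES contains no stereocentres or stereo-descriptors. I treat Marchantinquinone as achiral, and any helical or planar chirality of the cyclophane is not specified. No stereochemistry needs to be set, and the E/Z geometry of the intermediate stilbenes is erased by hydrogenation.

## Retrosynthetic overview
1. The quinone is made last, by Teuber (Fremy's salt) oxidation of a para-unsubstituted phenol on the ortho-aryloxy ring. One BBr3 step unmasks both the ring-C phenol and that oxidation precursor.
2. Both Ar–CH2CH2–Ar bridges come from sulfur extrusion. A 20-membered macrocyclic bis(dibenzyl sulfide) is oxidised to the disulfone, contracted by a double Ramberg–Bäcklund reaction to a bis-stilbene, and hydrogenated.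
3. The macrocycle is closed by Na2S double SN2 on a linear dibenzylic dibromide. A prior intermolecular thioether coupling fixes the ring order, avoiding the regio-scrambling of a 2+2 macrocyclisation.
4. The two diaryl ethers come from SNAr on aldehyde-activated fluoroarenes. Those aldehyde carbons become the Q–B bridge, and the benzylic alcohols on the phenol partners become the D–C bridge.
5. Order of ring formation: two ether-linked biaryl ether units, then the linear bis-aldehyde sulfide, then the 20-membered ring (Step 8), then the 18-membered ring by contraction (Step 10), then the quinone (Step 13).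

## Route

**Step 1**
Reactants: 1 (2-fluoro-3-methoxybenzaldehyde), 2 (3-hydroxybenzyl alcohol)
Product: 3 (2-[3-(hydroxymethyl)phenoxy]-3-methoxybenzaldehyde)
Conditions: K2CO3, DMF, 110 °C
Reagents that add atoms: none
Why: the phenoxide displaces the fluoride ortho to CHO in an SNAr; the aliphatic alcohol is not deprotonated by K2CO3, so the diaryl ether forms chemoselectively.

**Step 2**
Reactants: 4 (4-fluorobenzaldehyde), 5 (3-hydroxy-4-methoxybenzyl alcohol)
Product: 6 (4-[5-(hydroxymethyl)-2-methoxyphenoxy]benzaldehyde)
Conditions: K2CO3, DMF, 110 °C
Reagents that add atoms: none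
Why: the same aldehyde-activated SNAr gives the ring C–O–ring B ether, with the OMe ortho to the new ether oxygen as in the target.

**Step 3**
Reactants: 3
Product: 7 (2-[3-(bromomethyl)phenoxy]-3-methoxybenzaldehyde)
Conditions: PBr3, CH2Cl2, 0 °C
Reagents that add atoms: phosphorus tribromide, BrP(Br)Br
Why: PBr3 converts the benzylic alcohol to the bromide by SN2, and the hindered aryl aldehyde survives at 0 °C.

**Step 4**
Reactants: 6
Product: 8 (S-[3-(4-formylphenoxy)-4-methoxybenzyl] thioacetate)
Conditions: PPh3, DIAD, AcSH, THF, 0 °C
Reagents that add atoms: thioacetic acid, CC(=O)S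
Why: a Mitsunobu thioesterification gives the masked benzylic thiol and leaves the aldehyde untouched.

**Step 5**
Reactants: 7, 8
Product: 9 (dialdehyde dibenzyl sulfide, Q-CHO … D–CH2–S–CH2–C … B-CHO)
Conditions: 8 and K2CO3 in degassed MeOH/THF, rt, 15 min; then 7, rt
Reagents that add atoms: none
Why: in-situ methanolysis releases the thiolate, which alkylates the benzylic bromide in an intermolecular SN2. Each fragment carries only one such handle, so the D–S–C bridge is formed regio-unambiguously.

**Step 6**
Reactants: 9
Product: 10 (diol sulfide)
Conditions: NaBH4, EtOH/THF, 0 °C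
Reagents that add atoms: none (hydride only)
Why: hydride reduces both aryl aldehydes, and the thioether and aryl ethers are inert.

**Step 7**
Reactants: 10
Product: 11 (dibromide, BrCH2–Q … B–CH2Br)
Conditions: CBr4, PPh3, CH2Cl2, 0 °C; crude used at once
Reagents that add atoms: carbon tetrabromide, BrC(Br)(Br)Br
Why: an Appel reaction under neutral conditions (no aldehyde is left) converts both benzylic alcohols to bromides, and the short reaction time minimises sulfonium formation.

**Step 8**
Reactants: 11
Product: 12 (macrocyclic bis-sulfide, 20-membered)
Conditions: Na2S·9H2O (1.05 equiv), EtOH/THF 1:1, 60 °C, syringe-pump addition, 2 mM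
Reagents that add atoms: sodium sulfide, [Na+].[Na+].[S-2]
Why: intramolecular double SN2 at high dilution, in the manner of dithiacyclophane synthesis, closes the ring. The linear precursor has a single possible connectivity, so the Q–CH2–S–CH2–B bridge forms with no regio-ambiguity.

**Step 9**
Reactants: 12
Product: 13 (macrocyclic disulfone)
Conditions: mCPBA (5 equiv), CH2Cl2, 0 °C to rt
Reagents that add atoms: m-chloroperoxybenzoic acid, OOC(=O)c1cccc(Cl)c1
Why: sulfide oxidation through the sulfoxide to the sulfone; no aldehydes remain, so Baeyer–Villiger is not a concern.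

**Step 10**
Reactants: 13
Product: 14 (bis-stilbene macrocycle, 18-membered, E/Z unspecified)
Conditions: powdered KOH on Al2O3, CCl4, t-BuOH/CH2Cl2, rt
Reagents that add atoms: none (CCl4 is the halogenating oxidant and leaves as CHCl3)
Why: a Meyer-modified Ramberg–Bäcklund reaction works by α-chlorination, episulfone formation and SO2 loss. The acidic dibenzylic sulfones suit this, and it contracts the ring to the 18-membered cyclophane-diene. No stereocentre is created, because the alkene geometry is removed in Step 11.

**Step 11**
Reactants: 14
Product: 15 (saturated macrocyclic dimethyl ether)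
Conditions: H2 (1 atm), 10% Pd/C, EtOAc/MeOH, rt
Reagents that add atoms: none
Why: heterogeneous hydrogenation of both stilbene C=C bonds gives the two CH2CH2 bridges; no sulfur remains to poison the catalyst and no benzyl ethers are present.

**Step 12**
Reactants: 15
Product: 16 (macrocyclic diphenol)
Conditions: BBr3 (5 equiv), CH2Cl2, −78 °C to 0 °C
Reagents that add atoms: none (the methyl groups leave as MeBr)
Why: BBr3 demethylates both aryl methyl ethers, which are chelation-activated by the adjacent ether oxygens. This unveils the ring-C phenol of the target and the ring-Q phenol that carries the quinone oxygen, while the diaryl ethers survive at this temperature.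

**Step 13**
Reactants: 16
Product: 17 (Marchantinquinone)
Conditions: Fremy's salt (2.5 equiv), acetone/0.17 M aq. KH2PO4, rt
Reagents that add atoms: potassium nitrosodisulfonate, [K+].[K+].[O]N(S(=O)(=O)[O-])S(=O)(=O)[O-] (oxygen source, with water)
Why: Teuber oxidation of the ring-Q phenol at its free para position gives the 2-aryloxy-3-alkyl-p-quinone. The ring-C phenol is para-blocked and much less reactive, so it survives.

## Compound list
1 | 2-fluoro-3-methoxybenzaldehyde | COc1cccc(C=O)c1F | starting material
2 | 3-hydroxybenzyl alcohol | OCc1cccc(O)c1 | starting material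
3 | 2-[3-(hydroxymethyl)phenoxy]-3-methoxybenzaldehyde | COc1cccc(C=O)c1Oc1cccc(CO)c1 | intermediate
4 | 4-fluorobenzaldehyde | O=Cc1ccc(F)cc1 | starting material
5 | 3-hydroxy-4-methoxybenzyl alcohol | COc1ccc(CO)cc1O | starting material
6 | 4-[5-(hydroxymethyl)-2-methoxyphenoxy]benzaldehyde | COc1ccc(CO)cc1Oc1ccc(C=O)cc1 | intermediate
7 | 2-[3-(bromomethyl)phenoxy]-3-methoxybenzaldehyde | COc1cccc(C=O)c1Oc1cccc(CBr)c1 | intermediate
8 | S-[3-(4-formylphenoxy)-4-methoxybenzyl] thioacetate | COc1ccc(CSC(C)=O)cc1Oc1ccc(C=O)cc1 | intermediate
9 | linear dialdehyde dibenzyl sulfide | COc1cccc(C=O)c1Oc1cccc(CSCc2ccc(OC)c(Oc3ccc(C=O)cc3)c2)c1 | intermediate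
10 | linear diol sulfide | COc1cccc(CO)c1Oc1cccc(CSCc2ccc(OC)c(Oc3ccc(CO)cc3)c2)c1 | intermediate
11 | linear dibromide sulfide | COc1cccc(CBr)c1Oc1cccc(CSCc2ccc(OC)c(Oc3ccc(CBr)cc3)c2)c1 | intermediate
12 | macrocyclic bis-sulfide (20-membered) | COc1cccc2c1Oc1cccc(c1)CSCc1ccc(OC)c(c1)Oc1ccc(cc1)CSC2 | intermediate
13 | macrocyclic disulfone | COc1cccc2c1Oc1cccc(c1)CS(=O)(=O)Cc1ccc(OC)c(c1)Oc1ccc(cc1)CS(=O)(=O)C2 | intermediate
14 | macrocyclic bis-stilbene (18-membered, geometry unspecified) | COc1cccc2c1Oc1cccc(c1)C=Cc1ccc(OC)c(c1)Oc1ccc(cc1)C=C2 | intermediate
15 | saturated macrocyclic dimethyl ether | COc1cccc2c1Oc1cccc(c1)CCc1ccc(OC)c(c1)Oc1ccc(cc1)CC2 | intermediate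
16 | macrocyclic diphenol | Oc1cccc2c1Oc1cccc(c1)CCc1ccc(O)c(c1)Oc1ccc(cc1)CC2 | intermediate
17 | Marchantinquinone | O=C1C=CC(=O)C2=C1CCc1ccc(cc1)Oc1cc(ccc1O)CCc1cccc(c1)O2 | target

Formula check: 16 is C28H24O4 and 17 is C28H22O5. The target has no stereocentres.

## Totals
- **Total steps:** 13.
- **Longest linear sequence:** 11 steps, either 1→3→7→9→…→17 or 2/4/5→6→8→9→…→17.

## Three steps most likely to fail
1. **Step 8 (Na2S macrocyclisation).** Oligomers or cyclic sulfonium salts from the benzylic bromide attacking a sulfide can compete.
   - Fallback (changes approach): go back to dialdehyde 9 and close the Q–B bridge by intramolecular McMurry coupling (TiCl4/Zn, pyridine, high dilution) to the stilbene. Reduce it with diimide (sulfide-tolerant), then run sulfide → sulfone → Ramberg–Bäcklund → H2 on the D–C bridge to reach 15.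
2. **Step 10 (double Ramberg–Bäcklund on the strained disulfone).** Incomplete contraction, or halogenation and ring-opening side reactions, could occur.
   - Fallback (changes approach): skip the sulfones. S-methylate bis-sulfide 12 (MeOTf) and apply base-induced Stevens [1,2] ring contraction, then Raney Ni desulfurisation (Vögtle/Mitchell cyclophane method), to reach 15.
3. **Step 13 (Fremy oxidation).** The free ring-C phenol could be over-oxidised, or the quinone could be lost during work-up.
   - Fallback (changes approach): use 2-fluoro-3,6-dimethoxybenzaldehyde in place of 1 so that the Q ring carries a hydroquinone dimethyl ether. BBr3 then liberates the hydroquinone and the ring-C phenol together, and mild hydroquinone-selective oxidation (Ag2O or DDQ) gives 17 in place of the phenol oxidation.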